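**Retrosynthetic overview** (chromene numbering of 24: O1, C2, C3, C4, C4a, C5–C8, C8a)
1. 24 ⇐ methyl ester 23 (saponification) ⇐ prenyl 8-carboxylate 21 by decarboxylative, dearomative prenylation at C8, where the C8 configuration is set.
2. 21 ⇐ β-keto ester 18 + lactone ketene dithioacetal 5 by a one-flask [3+3] annulation with lactone-to-pyranone ring switch: C8–C8a and C6–C5 close the carbocycle first, then O1–C8a closes the dihydropyranone.
3. Enabling feature: the carbocycle C4a–C5–C6–C7–C8–C8a is 1,3,5-trioxygenated. C7 is a ketone flanked by its α-carbons C8 and C6 (a 1,3-dinucleophile). C8a–C4a–C5 is an acyl-malonyl unit whose end carbons are at the carboxylic acid level, and O1 is tied to C4a through C2–C3–C4. A dihydropyran-2,4-dione therefore supplies C5 as its lactone carbonyl and C8a as a dithioacetal carbon.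
4. 18 ⇐ β-keto ester 17 + iodide 10 (from (−)-verbenone 6); 17 ⇐ hemiester 15 ⇐ 3-pentylglutaric anhydride 14; 5 ⇐ methyl (R)-3-hydroxybutanoate 1.
5. Stereocentres: cyclobutane from 6; C2/C3 from 1 (Fráter–Seebach); side-chain C3 from anhydride desymmetrisation; C8 from the chiral palladium catalyst in step 16.

Key step: step 15

Assumption: 6 is used in high enantiomeric purity (7 can be enriched by crystallisation), and the catalyst antipode written in step 12 is taken to give the configuration shown, while the enantiomer of the ligand in step 16 is chosen so that 8R is formed; the sense of induction would be checked at those stages.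

**Step 1**
Reactants: 1 methyl (3R)-3-hydroxybutanoate
Product: 2 methyl (2R,3R)-3-hydroxy-2-methylbutanoate
Conditions: LiN(iPr)2 (2.2 equiv), THF, −78 to −20 °C; MeI, DMPU, −78 to 0 °C
Reagents that add atoms: iodomethane, CI
Why: Fráter–Seebach alkylation: the chelated dilithium alkoxide enolate should be methylated on the face away from the C3 methyl group, setting C2 anti to the hydroxyl as (2R,3R).

**Step 2**
Reactants: 2 methyl (2R,3R)-3-hydroxy-2-methylbutanoate
Product: 3 tert-butyl (4R,5R)-5-hydroxy-4-methyl-3-oxohexanoate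
Conditions: LiN(iPr)2, tert-butyl acetate (4 equiv), THF, −78 °C; then 2, −78 to −20 °C; aq. NH4Cl
Reagents that add atoms: tert-butyl acetate, CC(=O)OC(C)(C)C
Why: Crossed Claisen condensation of excess lithium tert-butyl acetate enolate with the methyl ester; the product is held as its β-keto ester enolate, so C4 should not epimerise.

**Step 3**
Reactants: 3 tert-butyl (4R,5R)-5-hydroxy-4-methyl-3-oxohexanoate
Product: 4 (5R,6R)-5,6-dimethyloxane-2,4-dione
Conditions: CF3CO2H, CH2Cl2, 0 °C to rt
Reagents that add atoms: none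
Why: Acidolysis of the tert-butyl ester and spontaneous δ-lactonisation of the 5-hydroxy-3-oxo acid, the standard entry to 6-substituted dihydropyran-2,4-diones, touches no stereocentre.

**Step 4**
Reactants: 4 (5R,6R)-5,6-dimethyloxane-2,4-dione
Product: 5 (5R,6R)-3-[bis(methylsulfanyl)methylidene]-5,6-dimethyloxane-2,4-dione
Conditions: K2CO3, CS2, DMF, 0 °C; MeI (2.2 equiv), rt
Reagents that add atoms: carbon disulfide, S=C=S; iodomethane, CI
Why: Ketene dithioacetal formation: the C3 carbanion of the cyclic 1,3-dicarbonyl adds to CS2 and the dithiocarboxylate is S-methylated twice, as with 4-hydroxy-2-pyranones and Meldrum's acid.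

**Step 5**
Reactants: 6 (1S,5S)-(−)-verbenone
Product: 7 (1S,3R)-3-acetyl-2,2-dimethylcyclobutane-1-carboxylic acid (cis-pinononic acid)
Conditions: RuCl3·xH2O (2 mol %), NaIO4 (4 equiv), EtOAc/MeCN/H2O, rt
Reagents that add atoms: sodium periodate, [Na+].[O-]I(=O)(=O)=O; water, O
Why: RuO4-type oxidative cleavage of the enone C=C with loss of one carbon as CO2 should give the cis keto acid with both ring stereocentres retained.

**Step 6**
Reactants: 7 (1S,3R)-3-acetyl-2,2-dimethylcyclobutane-1-carboxylic acid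
Product: 8 (1S,3S)-2,2-dimethyl-3-(prop-1-en-2-yl)cyclobutane-1-carboxylic acid
Conditions: Ph3PCH3Br, KOtBu (2.4 equiv), THF, 0 °C; then 7, 0 °C to rt; aq. HCl
Reagents that add atoms: methyltriphenylphosphonium bromide, C[P+](c1ccccc1)(c1ccccc1)c1ccccc1.[Br-]
Why: Wittig methylenation of the methyl ketone with preformed ylide; the carboxylate protects C1 and the low temperature should keep the cis relationship at C3.

**Step 7**
Reactants: 8 (1S,3S)-2,2-dimethyl-3-(prop-1-en-2-yl)cyclobutane-1-carboxylic acid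
Product: 9 [(1S,3S)-2,2-dimethyl-3-(prop-1-en-2-yl)cyclobutyl]methanol
Conditions: LiAlH4, Et2O, 0 °C to rt
Reagents that add atoms: none
Why: Hydride reduction of the acid to the primary alcohol; the 1,1-disubstituted alkene is inert.

**Step 8**
Reactants: 9 [(1S,3S)-2,2-dimethyl-3-(prop-1-en-2-yl)cyclobutyl]methanol
Product: 10 (1S,3S)-1-(iodomethyl)-2,2-dimethyl-3-(prop-1-en-2-yl)cyclobutane
Conditions: I2, PPh3, imidazole, CH2Cl2, 0 °C to rt
Reagents that add atoms: iodine, II
Why: Appel iodination, an SN2 displacement at the primary carbinol carbon, leaves the ring stereocentres untouched.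

**Step 9**
Reactants: 11 ethyl (2E)-oct-2-enoate
Product: 12 triethyl 2-pentylpropane-1,1,3-tricarboxylate
Conditions: diethyl malonate (1.2 equiv), NaOEt (0.2 equiv), EtOH, reflux
Reagents that add atoms: diethyl malonate, CCOC(=O)CC(=O)OCC
Why: Michael addition of the malonate anion to the enoate under thermodynamic control.

**Step 10**
Reactants: 12 triethyl 2-pentylpropane-1,1,3-tricarboxylate
Product: 13 3-pentylpentanedioic acid
Conditions: 6 M HCl, reflux
Reagents that add atoms: water, O
Why: Acidic ester hydrolysis followed by decarboxylation of the malonic acid unit gives the symmetric diacid.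

**Step 11**
Reactants: 13 3-pentylpentanedioic acid
Product: 14 4-pentyloxane-2,6-dione (3-pentylglutaric anhydride)
Conditions: Ac2O, reflux; distillation
Reagents that add atoms: none
Why: Cyclodehydration of the 1,5-diacid to the six-membered anhydride.

**Step 12**
Reactants: 14 4-pentyloxane-2,6-dione
Product: 15 (3R)-3-(2-methoxy-2-oxoethyl)octanoic acid
Conditions: (DHQ)2AQN (10 mol %), MeOH (10 equiv), Et2O, −40 °C
Reagents that add atoms: methanol, CO
Why: Cinchona alkaloid-catalysed enantioselective methanolysis (desymmetrisation of a prochiral 3-alkylglutaric anhydride) differentiates the enantiotopic carbonyl groups and sets C3 as R by catalyst control.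

**Step 13**
Reactants: 15 (3R)-3-(2-methoxy-2-oxoethyl)octanoic acid
Product: 17 7-methyl 1-prenyl (5R)-3-oxo-5-pentylheptanedioate, via acyl Meldrum's acid 16 (not isolated)
Conditions: Meldrum's acid, EDC·HCl, DMAP, CH2Cl2, 0 °C to rt; then 3-methylbut-2-en-1-ol, toluene, 85 °C
Reagents that add atoms: Meldrum's acid (2,2-dimethyl-1,3-dioxane-4,6-dione), CC1(C)OC(=O)CC(=O)O1; 3-methylbut-2-en-1-ol, CC(C)=CCO
Why: C-acylation of Meldrum's acid by the carbodiimide-activated acid and thermal alcoholysis through the acylketene gives the β-keto ester; the stereocentre is remote and unaffected.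

**Step 14**
Reactants: 17 7-methyl 1-prenyl (5R)-3-oxo-5-pentylheptanedioate; 10 (1S,3S)-1-(iodomethyl)-2,2-dimethyl-3-(prop-1-en-2-yl)cyclobutane
Product: 18 C2-(cyclobutylmethyl) β-keto ester (both C2 epimers)
Conditions: NaH (1.05 equiv), THF/DMF (4:1), 0 °C; then 10, 55 °C
Reagents that add atoms: none
Why: C-alkylation of the β-keto ester sodium enolate (SN2) with the primary iodide; the new C2 centre forms as both epimers, which is of no consequence because it is flattened in step 16.

**Step 15**
Reactants: 18 C2-(cyclobutylmethyl) β-keto ester; 5 (5R,6R)-3-[bis(methylsulfanyl)methylidene]-5,6-dimethyloxane-2,4-dione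
Product: 21 prenyl 8-carboxylate of the dearomatised chromanone core (both C8 epimers), via thioenol ether lactone 19 (not isolated), via ring-opened alkoxide 20 (not isolated)
Conditions: Cs2CO3 (0.3 equiv), DMF, 40 °C, N2 sweep; then KOtBu (1.5 equiv), THF, 0 °C to rt; aq. HCl
Reagents that add atoms: none
Why: Proposed new method: The caesium enolate of 18 at C2 (heptanedioate numbering, its only doubly activated carbon) should add to the bis(methylsulfanyl)methylidene carbon of 5 and expel methanethiolate (first C–C bond, 19); KOtBu then forms the ketone enolate at C4, which attacks the lactone carbonyl in a Claisen acylation that opens the lactone (second C–C bond, 20), and the freed alkoxide displaces the second methylsulfanyl group to close the dihydropyranone. The closest known reaction types are the [3+3] annulation of α-oxo ketene dithioacetals with 1,3-dinucleophilic ketones (Junjappa–Ila type) and carbanion-induced ring transformations of pyran-2-ones; new are the quaternary, non-aromatisable C8 and the lactone-to-pyranone switch. The carbocycle closes by 6-exo-trig acyl substitution at the lactone C=O and the dihydropyranone by 6-endo-trig oxa-Michael addition–elimination. C8 is the only new stereocentre and is deliberately left uncontrolled, since both epimers converge in step 16, while C3 of the chromanone (α to the ketone) should settle trans to the C2 methyl under the basic conditions. The step needs regioselectivity (C2 to the dithioacetal carbon, C4 to the lactone carbonyl), which the acidity gap between C2–H and C4–H and the sequential bases secure, and chemoselectivity for the lactone carbonyl over the ring ketone, which rests on fast rotation about the polarised push-pull C=C, on the reversibility of the aldol alternative and on the irreversible O-cyclisation and enolate formation after the Claisen step; loss of volatile CH3SH drives the first substitution.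

**Step 16**
Reactants: 21 prenyl 8-carboxylate of the dearomatised chromanone core
Product: 23 methyl ester of the target with (8R) configuration, via phenoxide 22 (not isolated)
Conditions: Pd2(dba)3 (2.5 mol %), DACH-phenyl bisphosphine [N,N′-trans-cyclohexane-1,2-diylbis(2-diphenylphosphanylbenzamide)] (6 mol %, antipode giving 8R), THF, 0 °C to rt
Reagents that add atoms: none
Why: Proposed new method: zerovalent palladium should ionise the prenyl ester, the β-keto carboxylate loses CO2 to give the planar aromatic phenoxide 22 (so both C8 epimers of 21 converge), and C8 attacks the ligand-bound η3-prenylpalladium cation at its unsubstituted terminus on the face selected by the chiral pocket, setting C8 as R under catalyst control, while C6 is shielded by its branched side chain and O-prenyl ethers re-ionise; the closest known reactions are the Tsuji–Trost decarboxylative asymmetric allylic alkylation of α-substituted β-keto allyl esters, palladium-catalysed allylic dearomatisation of phenols and linear-selective asymmetric prenylation of oxindoles.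

**Step 17**
Reactants: 23 methyl ester of the target
Product: 24 target acid
Conditions: LiOH (3 equiv), THF/H2O, 0 °C to rt; then 1 M HCl to pH 3
Reagents that add atoms: lithium hydroxide, [Li+].[OH-]
Why: Saponification of the methyl ester; the ring is protected as its vinylogous carboxylate anion and C3 of the chromanone is already in the stable trans arrangement.

**Compound list**
1 | methyl (3R)-3-hydroxybutanoate | O[C@H](C)CC(=O)OC | starting material
2 | methyl (2R,3R)-3-hydroxy-2-methylbutanoate | O[C@H](C)[C@@H](C)C(=O)OC | intermediate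
3 | tert-butyl (4R,5R)-5-hydroxy-4-methyl-3-oxohexanoate | O[C@H](C)[C@@H](C)C(=O)CC(=O)OC(C)(C)C | intermediate
4 | (5R,6R)-5,6-dimethyloxane-2,4-dione | C[C@H]1OC(=O)CC(=O)[C@@H]1C | intermediate
5 | (5R,6R)-3-[bis(methylsulfanyl)methylidene]-5,6-dimethyloxane-2,4-dione | C[C@H]1OC(=O)C(=C(SC)SC)C(=O)[C@@H]1C | intermediate
6 | (1S,5S)-4,6,6-trimethylbicyclo[3.1.1]hept-3-en-2-one, (−)-verbenone | CC1=CC(=O)[C@H]2C[C@@H]1C2(C)C | starting material
7 | (1S,3R)-3-acetyl-2,2-dimethylcyclobutane-1-carboxylic acid | OC(=O)[C@H]1C[C@@H](C(C)=O)C1(C)C | intermediate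
8 | (1S,3S)-2,2-dimethyl-3-(prop-1-en-2-yl)cyclobutane-1-carboxylic acid | OC(=O)[C@H]1C[C@@H](C(C)=C)C1(C)C | intermediate
9 | [(1S,3S)-2,2-dimethyl-3-(prop-1-en-2-yl)cyclobutyl]methanol | OC[C@H]1C[C@@H](C(C)=C)C1(C)C | intermediate
10 | (1S,3S)-1-(iodomethyl)-2,2-dimethyl-3-(prop-1-en-2-yl)cyclobutane | IC[C@H]1C[C@@H](C(C)=C)C1(C)C | intermediate
11 | ethyl (2E)-oct-2-enoate | CCCCC/C=C/C(=O)OCC | starting material
12 | triethyl 2-pentylpropane-1,1,3-tricarboxylate (racemic) | CCCCCC(CC(=O)OCC)C(C(=O)OCC)C(=O)OCC | intermediate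
13 | 3-pentylpentanedioic acid | CCCCCC(CC(=O)O)CC(=O)O | intermediate
14 | 4-pentyloxane-2,6-dione | CCCCCC1CC(=O)OC(=O)C1 | intermediate
15 | (3R)-3-(2-methoxy-2-oxoethyl)octanoic acid | OC(=O)C[C@@H](CCCCC)CC(=O)OC | intermediate
16 | methyl (3R)-3-[2-(2,2-dimethyl-4,6-dioxo-1,3-dioxan-5-ylidene)-2-hydroxyethyl]octanoate | CC1(C)OC(=O)C(=C(O)C[C@@H](CCCCC)CC(=O)OC)C(=O)O1 | intermediate
17 | 7-methyl 1-(3-methylbut-2-en-1-yl) (5R)-3-oxo-5-pentylheptanedioate | CC(C)=CCOC(=O)CC(=O)C[C@@H](CCCCC)CC(=O)OC | intermediate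
18 | 7-methyl 1-(3-methylbut-2-en-1-yl) (5R)-2-{[(1R,3S)-2,2-dimethyl-3-(prop-1-en-2-yl)cyclobutyl]methyl}-3-oxo-5-pentylheptanedioate (both C2 epimers) | CC(C)=CCOC(=O)C(C[C@H]1C[C@@H](C(C)=C)C1(C)C)C(=O)C[C@@H](CCCCC)CC(=O)OC | intermediate
19 | 7-methyl 1-(3-methylbut-2-en-1-yl) (5R)-2-{[(1R,3S)-2,2-dimethyl-3-(prop-1-en-2-yl)cyclobutyl]methyl}-2-{[(5R,6R)-5,6-dimethyl-2,4-dioxooxan-3-ylidene](methylsulfanyl)methyl}-3-oxo-5-pentylheptanedioate | C[C@H]1OC(=O)C(=C(SC)C(C[C@H]2C[C@@H](C(C)=C)C2(C)C)(C(=O)OCC=C(C)C)C(=O)C[C@@H](CCCCC)CC(=O)OC)C(=O)[C@@H]1C | intermediate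
20 | 3-methylbut-2-en-1-yl 1-{[(1R,3S)-2,2-dimethyl-3-(prop-1-en-2-yl)cyclobutyl]methyl}-4-hydroxy-3-[(2R,3R)-3-hydroxy-2-methylbutanoyl]-5-[(3S)-1-methoxy-1-oxooctan-3-yl]-2-(methylsulfanyl)-6-oxocyclohexa-2,4-diene-1-carboxylate (present as its potassium alkoxide, drawn neutral) | CSC1=C(C(=O)[C@H](C)[C@@H](C)O)C(O)=C([C@@H](CCCCC)CC(=O)OC)C(=O)C1(C[C@H]2C[C@@H](C(C)=C)C2(C)C)C(=O)OCC=C(C)C | intermediate
21 | 3-methylbut-2-en-1-yl (2R,3R)-8-{[(1R,3S)-2,2-dimethyl-3-(prop-1-en-2-yl)cyclobutyl]methyl}-5-hydroxy-6-[(3S)-1-methoxy-1-oxooctan-3-yl]-2,3-dimethyl-4,7-dioxo-3,4,7,8-tetrahydro-2H-chromene-8-carboxylate (both C8 epimers) | C=C(C)[C@@H]1C[C@H](CC2(C(=O)OCC=C(C)C)C(=O)C([C@@H](CCCCC)CC(=O)OC)=C(O)C3=C2O[C@H](C)[C@@H](C)C3=O)C1(C)C | intermediate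
22 | methyl (3S)-3-[(2R,3R)-8-{[(1R,3S)-2,2-dimethyl-3-(prop-1-en-2-yl)cyclobutyl]methyl}-5,7-dihydroxy-2,3-dimethyl-4-oxo-3,4-dihydro-2H-chromen-6-yl]octanoate (present as phenoxide paired with the prenylpalladium cation, drawn as the neutral phenol) | C=C(C)[C@@H]1C[C@H](Cc2c(O)c([C@@H](CCCCC)CC(=O)OC)c(O)c3c2O[C@H](C)[C@@H](C)C3=O)C1(C)C | intermediate
23 | methyl (3S)-3-[(2R,3R,8R)-8-{[(1R,3S)-2,2-dimethyl-3-(prop-1-en-2-yl)cyclobutyl]methyl}-5-hydroxy-2,3-dimethyl-8-(3-methylbut-2-en-1-yl)-4,7-dioxo-3,4,7,8-tetrahydro-2H-chromen-6-yl]octanoate | C=C(C)[C@@H]1C[C@H](C[C@@]2(CC=C(C)C)C(=O)C([C@@H](CCCCC)CC(=O)OC)=C(O)C3=C2O[C@H](C)[C@@H](C)C3=O)C1(C)C | intermediate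
24 | (3S)-3-[(2R,3R,8R)-8-{[(1R,3S)-2,2-dimethyl-3-(prop-1-en-2-yl)cyclobutyl]methyl}-5-hydroxy-2,3-dimethyl-8-(3-methylbut-2-en-1-yl)-4,7-dioxo-3,4,7,8-tetrahydro-2H-chromen-6-yl]octanoic acid | C=C(C)[C@@H]1C[C@H](C[C@@]2(CC=C(C)C)C(=O)C([C@@H](CCCCC)CC(=O)O)=C(O)C3=C2O[C@H](C)[C@@H](C)C3=O)C1(C)C | target

**Totals**
Total step count: 17. Longest linear sequence: 9 steps (11 to 24, steps 9–17).

**Steps most likely to fail**

Step 15 (proposed new method). The first addition–elimination at the congested, fully substituted carbon may revert, or the ketone enolate may close onto the ring ketone (aldol) instead of the lactone carbonyl, so that the ring switch never starts. The fallback makes the same two bonds stepwise with an open-chain, O-silylated electrophile and closes the heterocycle last, each operation being a known reaction type. It sets out from 2, which would be silylated (TBSCl, imidazole) to methyl (2R,3R)-3-[(tert-butyldimethylsilyl)oxy]-2-methylbutanoate F1. Crossed Claisen condensation with the lithium enolate of methyl acetate would give methyl (4R,5R)-5-[(tert-butyldimethylsilyl)oxy]-4-methyl-3-oxohexanoate F2, and CS2/K2CO3/MeI would convert this into methyl (4R,5R)-2-[bis(methylsulfanyl)methylidene]-5-[(tert-butyldimethylsilyl)oxy]-4-methyl-3-oxohexanoate F3. Addition–elimination of the sodium enolate of 18 to F3 would give the open-chain adduct, 7-methyl 1-(3-methylbut-2-en-1-yl) (5R)-2-[(4R,5R)-5-[(tert-butyldimethylsilyl)oxy]-2-(methoxycarbonyl)-4-methyl-1-(methylsulfanyl)-3-oxohex-1-en-1-yl]-2-{[(1R,3S)-2,2-dimethyl-3-(prop-1-en-2-yl)cyclobutyl]methyl}-3-oxo-5-pentylheptanedioate F4, which would be isolated. Dieckmann cyclisation (KOtBu, THF) onto the methyl ester would give the carbocycle, 3-methylbut-2-en-1-yl 3-[(2R,3R)-3-[(tert-butyldimethylsilyl)oxy]-2-methylbutanoyl]-1-{[(1R,3S)-2,2-dimethyl-3-(prop-1-en-2-yl)cyclobutyl]methyl}-4-hydroxy-5-[(3S)-1-methoxy-1-oxooctan-3-yl]-2-(methylsulfanyl)-6-oxocyclohexa-2,4-diene-1-carboxylate F5. Bu4NF would then unmask the alcohol, which closes the dihydropyranone by displacing the remaining methylsulfanyl group, as in 2-(methylsulfanyl)chromone syntheses, and the route is rejoined at 21.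

Step 16 (proposed new method). Facial discrimination at the planar C8 of the phenoxide may be insufficient, or the prenyl group may be transferred to C6, to oxygen or through its tertiary terminus. The fallback sets out from 21 and gives up catalyst control in favour of separation. Deallylative decarboxylation with Pd(PPh3)4 and morpholine in THF would give the phenol 22, which would be isolated. Classical alkylative dearomatisation with prenyl bromide and NaOMe in MeOH at 0 °C, as used for dialkylated acylphloroglucinols, should give 23 together with its C8 epimer, methyl (3S)-3-[(2R,3R,8S)-8-{[(1R,3S)-2,2-dimethyl-3-(prop-1-en-2-yl)cyclobutyl]methyl}-5-hydroxy-2,3-dimethyl-8-(3-methylbut-2-en-1-yl)-4,7-dioxo-3,4,7,8-tetrahydro-2H-chromen-6-yl]octanoate F6. The two would be separated by preparative HPLC, and the route is rejoined at 23.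

Step 14. SN2 displacement at the β-branched primary iodide may be slow, so that O-alkylation or E2 elimination takes over. The fallback replaces substitution by reductive alkylation and sets out from 9, which would be oxidised with Dess–Martin periodinane to (1S,3S)-2,2-dimethyl-3-(prop-1-en-2-yl)cyclobutane-1-carbaldehyde F7. Knoevenagel condensation with 17 (piperidinium acetate, CH2Cl2, rt) would give 7-methyl 1-(3-methylbut-2-en-1-yl) (5R)-2-{[(1R,3S)-2,2-dimethyl-3-(prop-1-en-2-yl)cyclobutyl]methylidene}-3-oxo-5-pentylheptanedioate F8, which would be reduced in the same flask with Hantzsch ester; the route is rejoined at 18.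

**Further compounds**
F1 | step 15 | methyl (2R,3R)-3-[(tert-butyldimethylsilyl)oxy]-2-methylbutanoate | CC(C)(C)[Si](C)(C)O[C@H](C)[C@@H](C)C(=O)OC
F2 | step 15 | methyl (4R,5R)-5-[(tert-butyldimethylsilyl)oxy]-4-methyl-3-oxohexanoate | CC(C)(C)[Si](C)(C)O[C@H](C)[C@@H](C)C(=O)CC(=O)OC
F3 | step 15 | methyl (4R,5R)-2-[bis(methylsulfanyl)methylidene]-5-[(tert-butyldimethylsilyl)oxy]-4-methyl-3-oxohexanoate | CC(C)(C)[Si](C)(C)O[C@H](C)[C@@H](C)C(=O)C(=C(SC)SC)C(=O)OC
F4 | step 15 | 7-methyl 1-(3-methylbut-2-en-1-yl) (5R)-2-[(4R,5R)-5-[(tert-butyldimethylsilyl)oxy]-2-(methoxycarbonyl)-4-methyl-1-(methylsulfanyl)-3-oxohex-1-en-1-yl]-2-{[(1R,3S)-2,2-dimethyl-3-(prop-1-en-2-yl)cyclobutyl]methyl}-3-oxo-5-pentylheptanedioate | CC(C)(C)[Si](C)(C)O[C@H](C)[C@@H](C)C(=O)C(C(=O)OC)=C(SC)C(C[C@H]1C[C@@H](C(C)=C)C1(C)C)(C(=O)OCC=C(C)C)C(=O)C[C@@H](CCCCC)CC(=O)OC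
F5 | step 15 | 3-methylbut-2-en-1-yl 3-[(2R,3R)-3-[(tert-butyldimethylsilyl)oxy]-2-methylbutanoyl]-1-{[(1R,3S)-2,2-dimethyl-3-(prop-1-en-2-yl)cyclobutyl]methyl}-4-hydroxy-5-[(3S)-1-methoxy-1-oxooctan-3-yl]-2-(methylsulfanyl)-6-oxocyclohexa-2,4-diene-1-carboxylate | CSC1=C(C(=O)[C@H](C)[C@@H](C)O[Si](C)(C)C(C)(C)C)C(O)=C([C@@H](CCCCC)CC(=O)OC)C(=O)C1(C[C@H]2C[C@@H](C(C)=C)C2(C)C)C(=O)OCC=C(C)C
F6 | step 16 | methyl (3S)-3-[(2R,3R,8S)-8-{[(1R,3S)-2,2-dimethyl-3-(prop-1-en-2-yl)cyclobutyl]methyl}-5-hydroxy-2,3-dimethyl-8-(3-methylbut-2-en-1-yl)-4,7-dioxo-3,4,7,8-tetrahydro-2H-chromen-6-yl]octanoate | C=C(C)[C@@H]1C[C@H](C[C@]2(CC=C(C)C)C(=O)C([C@@H](CCCCC)CC(=O)OC)=C(O)C3=C2O[C@H](C)[C@@H](C)C3=O)C1(C)C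
F7 | step 14 | (1S,3S)-2,2-dimethyl-3-(prop-1-en-2-yl)cyclobutane-1-carbaldehyde | O=C[C@H]1C[C@@H](C(C)=C)C1(C)C
F8 | step 14 | 7-methyl 1-(3-methylbut-2-en-1-yl) (5R)-2-{[(1R,3S)-2,2-dimethyl-3-(prop-1-en-2-yl)cyclobutyl]methylidene}-3-oxo-5-pentylheptanedioate | CC(C)=CCOC(=O)C(=C[C@H]1C[C@@H](C(C)=C)C1(C)C)C(=O)C[C@@H](CCCCC)CC(=O)OC
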